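**Plan**

1. Retrosynthetic cuts, in order: the two MOM ether C–O bonds; then, together, the C2'–O bond and the C3'–CH= bond of the dimethylpyran on ring B (back to a C2'≡C3' aryne and 3-methylbut-2-enal); the C6–prenyl bond; O1–C2 of ring C; C3–C4.
2. The feature that allows the pyran-forming event: on ring B the pyran oxygen (C2') and the pyran CH= (C3') sit on neighbouring carbons directly beside the C4' oxygen. A C2'≡C3' aryne flanked by C4'–O is polarised so that a carbonyl oxygen adds at C2' and its carbon at C3'. The unit O–CMe2–CH=CH contains exactly the atoms of 3-methylbut-2-enal.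
3. Forward: fragment 1 (ring-B arylacetic acid from a benzofuranone whose lactone tells the two ring-B oxygens apart) and fragment 2 (ring-A benzyl bromide) are joined by enolate alkylation (C3–C4). Reduction and Mitsunobu closure give ring C. Silylation, prenylation and carbamate-to-triflate exchange set up the aryne, which builds the pyran ring. MOM removal is last.
4. Helpers: the diethylcarbamate masks O–C2' and directs metalation to C3'; Me3Si and OTf trigger the aryne and both leave in the key step; allyl caps the ring-A oxygen until ring C is closed; the MOM ethers come off in the final step.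
5. Stereochemistry: the only stereocentre, C3 (R), comes from (4R)-4-benzyl-1,3-oxazolidin-2-one in the enolate alkylation and is not a reacting atom afterwards.

Key step: step 15

Remark on the chemistry: 6-hydroxy-1-benzofuran-2(3H)-one and 5-bromo-2,4-dihydroxybenzaldehyde are taken as catalogue materials, and the facial selectivity of the alkylation is assigned from the usual chelated Z-enolate model.

**Route**

Step 1
Reactants: 1 6-hydroxy-1-benzofuran-2(3H)-one
Product: 2 6-(methoxymethoxy)-1-benzofuran-2(3H)-one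
Conditions: MeOCH2Cl (1.2 equiv), i-Pr2NEt (1.5 equiv), CH2Cl2, 0 °C to rt
Reagents that add atoms: chloromethyl methyl ether, COCCl
Why: Williamson-type O-alkylation of the only free phenol under mild amine buffering should leave the lactone intact, so the future C4' oxygen carries MOM while the future C2' oxygen stays masked in the lactone ring.

Step 2
Reactants: 2 6-(methoxymethoxy)-1-benzofuran-2(3H)-one
Product: 5 [2-(diethylcarbamoyloxy)-4-(methoxymethoxy)phenyl]acetic acid, via sodium phenoxide ester 3 (not isolated), via carbamate methyl ester 4 (not isolated)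
Conditions: NaOMe (1.05 equiv), MeOH–THF, 0 °C; Et2NC(O)Cl (1.3 equiv), 50 °C; then LiOH, H2O, rt; 1 M HCl to pH 4 at 0 °C
Reagents that add atoms: N,N-diethylcarbamoyl chloride, CCN(CC)C(=O)Cl; lithium hydroxide, [Li+].[OH-]
Why: Methoxide opens the strained aryl lactone by transesterification and frees only the C2' phenoxide, which is O-carbamoylated in the same flask, and the methyl ester is then saponified under conditions an aryl N,N-dialkylcarbamate tolerates (lactone opening, carbamate formation, ester hydrolysis).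

Step 3
Reactants: 5 [2-(diethylcarbamoyloxy)-4-(methoxymethoxy)phenyl]acetic acid; 6 (4R)-4-benzyl-1,3-oxazolidin-2-one
Product: 8 (4R)-4-benzyl-3-{[2-(diethylcarbamoyloxy)-4-(methoxymethoxy)phenyl]acetyl}-1,3-oxazolidin-2-one, via mixed pivalic anhydride 7 (not isolated)
Conditions: t-BuCOCl, Et3N, THF, −20 °C; then 6, LiCl, rt
Reagents that add atoms: none
Why: N-acylation of the oxazolidinone by the mixed anhydride under LiCl/Et3N activation (Evans auxiliary attachment) avoids strong base, so the acidic benzylic methylene and the carbamate are not touched.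

Step 4
Reactants: 9 5-bromo-2,4-dihydroxybenzaldehyde
Product: 11 2-(allyloxy)-5-bromo-4-(methoxymethoxy)benzaldehyde, via mono-MOM ether 10 (not isolated)
Conditions: MeOCH2Cl (1.05 equiv), K2CO3, acetone, 0 °C to rt; then allyl bromide (1.5 equiv), 56 °C
Reagents that add atoms: chloromethyl methyl ether, COCCl; allyl bromide, C=CCBr
Why: Sequential Williamson etherification in which the 4-OH (para to the formyl group, not hydrogen-bonded) should react first and the chelated 2-OH is then allylated on heating, giving the two ring-A oxygens different protecting groups.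

Step 5
Reactants: 11 2-(allyloxy)-5-bromo-4-(methoxymethoxy)benzaldehyde
Product: 12 [2-(allyloxy)-5-bromo-4-(methoxymethoxy)phenyl]methanol
Conditions: NaBH4, MeOH, 0 °C
Reagents that add atoms: none
Why: Chemoselective borohydride reduction of the aldehyde; aryl bromide, MOM acetal and allyl ether are inert to NaBH4.

Step 6
Reactants: 12 [2-(allyloxy)-5-bromo-4-(methoxymethoxy)phenyl]methanol
Product: 13 1-(allyloxy)-4-bromo-2-(bromomethyl)-5-(methoxymethoxy)benzene
Conditions: CBr4, PPh3, CH2Cl2, 0 °C; used at once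
Reagents that add atoms: carbon tetrabromide, BrC(Br)(Br)Br
Why: Appel bromination converts the benzylic alcohol into the bromide under neutral conditions that spare the MOM acetal, and the electron-rich bromide is taken on without storage.

Step 7
Reactants: 8 (4R)-4-benzyl-3-{[2-(diethylcarbamoyloxy)-4-(methoxymethoxy)phenyl]acetyl}-1,3-oxazolidin-2-one; 13 1-(allyloxy)-4-bromo-2-(bromomethyl)-5-(methoxymethoxy)benzene
Product: 15 (4R)-4-benzyl-3-{(2R)-3-[2-(allyloxy)-5-bromo-4-(methoxymethoxy)phenyl]-2-[2-(diethylcarbamoyloxy)-4-(methoxymethoxy)phenyl]propanoyl}-1,3-oxazolidin-2-one, via sodium Z-enolate 14 (not isolated)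
Conditions: NaN(SiMe3)2 (1.05 equiv), THF, −78 °C; then 13 (1.3 equiv), −78 to −45 °C; AcOH quench at −78 °C
Reagents that add atoms: none
Why: Evans asymmetric alkylation, in which the chelated Z-enolate is benzylated on the face opposite the C4 benzyl group of the (R)-auxiliary and so should set the (R) centre that becomes C3, while the low temperature keeps the α-aryl centre from epimerising and the carbamate from migrating to carbon.

Step 8
Reactants: 15 (4R)-4-benzyl-3-{(2R)-3-[2-(allyloxy)-5-bromo-4-(methoxymethoxy)phenyl]-2-[2-(diethylcarbamoyloxy)-4-(methoxymethoxy)phenyl]propanoyl}-1,3-oxazolidin-2-one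
Product: 16 2-{(2R)-1-[2-(allyloxy)-5-bromo-4-(methoxymethoxy)phenyl]-3-hydroxypropan-2-yl}-5-(methoxymethoxy)phenyl diethylcarbamate
Conditions: LiBH4, H2O (1.1 equiv), Et2O–THF, 0 °C
Reagents that add atoms: none
Why: Reductive removal of the auxiliary by LiBH4 at the exocyclic imide carbonyl should give the primary alcohol under cold, non-basic conditions, so the stereocentre is retained and bromide, allyl ether and tertiary carbamate survive.

Step 9
Reactants: 16 2-{(2R)-1-[2-(allyloxy)-5-bromo-4-(methoxymethoxy)phenyl]-3-hydroxypropan-2-yl}-5-(methoxymethoxy)phenyl diethylcarbamate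
Product: 17 2-{(2R)-1-[5-bromo-2-hydroxy-4-(methoxymethoxy)phenyl]-3-hydroxypropan-2-yl}-5-(methoxymethoxy)phenyl diethylcarbamate
Conditions: Pd(PPh3)4 (5 mol %), morpholine (5 equiv), THF, rt
Reagents that add atoms: none
Why: Tsuji–Trost-type allyl transfer from the aryl allyl ether to morpholine by zerovalent palladium frees the ring-A phenol under neutral conditions at a temperature where the electron-rich aryl bromide should not undergo oxidative addition.

Step 10
Reactants: 17 2-{(2R)-1-[5-bromo-2-hydroxy-4-(methoxymethoxy)phenyl]-3-hydroxypropan-2-yl}-5-(methoxymethoxy)phenyl diethylcarbamate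
Product: 18 2-[(3R)-6-bromo-7-(methoxymethoxy)chroman-3-yl]-5-(methoxymethoxy)phenyl diethylcarbamate
Conditions: PPh3, DIAD, THF, 0 °C to rt
Reagents that add atoms: none
Why: Intramolecular Mitsunobu etherification (6-exo-tet attack of the ring-A phenol oxygen on the activated primary carbinol carbon) should close ring C, since the ring-B oxygen next to the side chain is blocked as the carbamate and the stereocentre is not a reacting atom.

Step 11
Reactants: 18 2-[(3R)-6-bromo-7-(methoxymethoxy)chroman-3-yl]-5-(methoxymethoxy)phenyl diethylcarbamate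
Product: 20 6-[(3R)-6-bromo-7-(methoxymethoxy)chroman-3-yl]-3-(methoxymethoxy)-2-(trimethylsilyl)phenyl diethylcarbamate, via C3' aryllithium 19 (not isolated)
Conditions: LiN(i-Pr)2 (2 equiv), Me3SiCl (4 equiv, present from the start), THF, −78 °C
Reagents that add atoms: chlorotrimethylsilane, C[Si](C)(C)Cl
Why: Directed ortho-metalation with in situ silyl trapping, in which C3'–H (flanked by the O-carbamate and the OMOM group, and the only position ortho to the carbamate) is the most acidic ring proton, a lithium amide leaves the aryl bromide alone, and the silyl chloride captures the aryllithium before the carbamoyl group can migrate.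

Step 12
Reactants: 20 6-[(3R)-6-bromo-7-(methoxymethoxy)chroman-3-yl]-3-(methoxymethoxy)-2-(trimethylsilyl)phenyl diethylcarbamate
Product: 23 3-(methoxymethoxy)-6-[(3R)-7-(methoxymethoxy)-6-(3-methylbut-2-en-1-yl)chroman-3-yl]-2-(trimethylsilyl)phenyl diethylcarbamate, via C6 aryllithium 21 (not isolated), via arylcopper 22 (not isolated)
Conditions: n-BuLi (1.05 equiv), THF, −78 °C; CuBr·SMe2 (1.1 equiv), −78 °C; prenyl bromide (1.5 equiv), −78 to 0 °C
Reagents that add atoms: 1-bromo-3-methylbut-2-ene, CC(C)=CCBr
Why: Bromine–lithium exchange (faster than addition to the now doubly flanked carbamate), transmetalation to copper and allylic substitution at the unhindered primary carbon of prenyl bromide should give the linear prenyl group at C6.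

Step 13
Reactants: 23 3-(methoxymethoxy)-6-[(3R)-7-(methoxymethoxy)-6-(3-methylbut-2-en-1-yl)chroman-3-yl]-2-(trimethylsilyl)phenyl diethylcarbamate
Product: 24 3-(methoxymethoxy)-6-[(3R)-7-(methoxymethoxy)-6-(3-methylbut-2-en-1-yl)chroman-3-yl]-2-(trimethylsilyl)phenol
Conditions: LiAlH4 (3 equiv), THF, 0 to 65 °C
Reagents that add atoms: none
Why: Reductive cleavage of the aryl O-carbamate (hydride addition to the carbamate carbonyl, loss of the phenoxide) should free the C2' phenol, since MOM ethers, the arylsilane and the isolated alkene are inert to LiAlH4.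

Step 14
Reactants: 24 3-(methoxymethoxy)-6-[(3R)-7-(methoxymethoxy)-6-(3-methylbut-2-en-1-yl)chroman-3-yl]-2-(trimethylsilyl)phenol
Product: 25 3-(methoxymethoxy)-6-[(3R)-7-(methoxymethoxy)-6-(3-methylbut-2-en-1-yl)chroman-3-yl]-2-(trimethylsilyl)phenyl trifluoromethanesulfonate
Conditions: (CF3SO2)2O (1.3 equiv), pyridine, CH2Cl2, −20 to 0 °C
Reagents that add atoms: trifluoromethanesulfonic anhydride, O=S(=O)(OS(=O)(=O)C(F)(F)F)C(F)(F)F
Why: O-sulfonylation of the hindered phenol under pyridine buffering should give the ortho-silylaryl triflate, the standard fluoride-triggered aryne precursor, without harm to MOM ethers or alkene.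

Step 15
Reactants: 25 3-(methoxymethoxy)-6-[(3R)-7-(methoxymethoxy)-6-(3-methylbut-2-en-1-yl)chroman-3-yl]-2-(trimethylsilyl)phenyl trifluoromethanesulfonate; 26 3-methylbut-2-enal
Product: 30 5-(methoxymethoxy)-8-[(3R)-7-(methoxymethoxy)-6-(3-methylbut-2-en-1-yl)chroman-3-yl]-2,2-dimethyl-2H-chromene, via aryne 27 (not isolated), via benzoxete 28 (not isolated), via ortho-quinone methide 29 (not isolated)
Conditions: CsF (3 equiv), 26 (5 equiv), MeCN, 25 to 50 °C
Reagents that add atoms: none
Why: Fluoride attacks silicon in 25 and the aryl anion expels triflate to give aryne 27; the carbonyl oxygen of 26 adds to C2', the aryne carbon remote from the C4' oxygen, and the anion at C3' closes onto the carbonyl carbon (formal [2+2]) to give benzoxete 28. Thermal 4π-electrocyclic opening of 28 gives the ortho-quinone methide 29, an oxatriene whose disrotatory oxa-6π-electrocyclisation closes the six-membered pyran ring through the new O–CMe2 bond and restores aromaticity. The closest known reaction type is the annulation of arynes with α,β-unsaturated aldehydes to 2H-chromenes, related to aryne insertion into the C=O bond of formamides. The four-membered ring closes by addition of the C3' anion to the oxocarbenium carbon and the pyran ring by 6π-electrocyclisation; no stereocentre is formed, and C3 lies away from any acidic or ionising site. The step needs regioselectivity (O on C2', C on C3'), which the inductively withdrawing C4'–OMOM group should secure by distorting the aryne toward attack at C2' despite the neighbouring chromanyl group; it also needs chemoselectivity over an ene reaction of the prenyl group and over hetero-Diels–Alder addition, which the excess aldehyde and the β,β-dimethyl substitution of 26 should secure.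

Step 16
Reactants: 30 5-(methoxymethoxy)-8-[(3R)-7-(methoxymethoxy)-6-(3-methylbut-2-en-1-yl)chroman-3-yl]-2,2-dimethyl-2H-chromene
Product: 31 8-[(3R)-7-hydroxy-6-(3-methylbut-2-en-1-yl)chroman-3-yl]-2,2-dimethyl-2H-chromen-5-ol
Conditions: HCl (1 M in MeOH), 25 to 40 °C, short reaction time
Reagents that add atoms: none
Why: Acid-catalysed transacetalisation of the two aryl MOM ethers to dimethoxymethane, a deprotection in common use on prenylated phenols and 2,2-dimethylchromenes when exposure is kept short, should free both phenols without cyclising the ortho-prenylphenol or touching C3.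

**Compound list**

1 | 6-hydroxy-1-benzofuran-2(3H)-one | O=C1Cc2ccc(O)cc2O1 | starting material
2 | 6-(methoxymethoxy)-1-benzofuran-2(3H)-one | O=C1Cc2ccc(OCOC)cc2O1 | intermediate
3 | sodium 2-(2-methoxy-2-oxoethyl)-5-(methoxymethoxy)phenolate | [Na+].[O-]c1cc(OCOC)ccc1CC(=O)OC | intermediate
4 | methyl [2-(diethylcarbamoyloxy)-4-(methoxymethoxy)phenyl]acetate | COC(=O)Cc1ccc(OCOC)cc1OC(=O)N(CC)CC | intermediate
5 | [2-(diethylcarbamoyloxy)-4-(methoxymethoxy)phenyl]acetic acid | OC(=O)Cc1ccc(OCOC)cc1OC(=O)N(CC)CC | intermediate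
6 | (4R)-4-benzyl-1,3-oxazolidin-2-one | O=C1N[C@H](Cc2ccccc2)CO1 | starting material
7 | [2-(diethylcarbamoyloxy)-4-(methoxymethoxy)phenyl]acetic pivalic anhydride | CC(C)(C)C(=O)OC(=O)Cc1ccc(OCOC)cc1OC(=O)N(CC)CC | intermediate
8 | (4R)-4-benzyl-3-{[2-(diethylcarbamoyloxy)-4-(methoxymethoxy)phenyl]acetyl}-1,3-oxazolidin-2-one | O=C1OC[C@@H](Cc2ccccc2)N1C(=O)Cc1ccc(OCOC)cc1OC(=O)N(CC)CC | intermediate
9 | 5-bromo-2,4-dihydroxybenzaldehyde | O=Cc1cc(Br)c(O)cc1O | starting material
10 | 5-bromo-2-hydroxy-4-(methoxymethoxy)benzaldehyde | O=Cc1cc(Br)c(OCOC)cc1O | intermediate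
11 | 2-(allyloxy)-5-bromo-4-(methoxymethoxy)benzaldehyde | O=Cc1cc(Br)c(OCOC)cc1OCC=C | intermediate
12 | [2-(allyloxy)-5-bromo-4-(methoxymethoxy)phenyl]methanol | OCc1cc(Br)c(OCOC)cc1OCC=C | intermediate
13 | 1-(allyloxy)-4-bromo-2-(bromomethyl)-5-(methoxymethoxy)benzene | BrCc1cc(Br)c(OCOC)cc1OCC=C | intermediate
14 | sodium (Z)-enolate of imide 8 | [Na+].[O-]/C(=C\c1ccc(OCOC)cc1OC(=O)N(CC)CC)N1[C@H](Cc2ccccc2)COC1=O | intermediate
15 | (4R)-4-benzyl-3-{(2R)-3-[2-(allyloxy)-5-bromo-4-(methoxymethoxy)phenyl]-2-[2-(diethylcarbamoyloxy)-4-(methoxymethoxy)phenyl]propanoyl}-1,3-oxazolidin-2-one | O=C1OC[C@@H](Cc2ccccc2)N1C(=O)[C@@H](c1ccc(OCOC)cc1OC(=O)N(CC)CC)Cc1cc(Br)c(OCOC)cc1OCC=C | intermediate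
16 | 2-{(2R)-1-[2-(allyloxy)-5-bromo-4-(methoxymethoxy)phenyl]-3-hydroxypropan-2-yl}-5-(methoxymethoxy)phenyl diethylcarbamate | OC[C@@H](c1ccc(OCOC)cc1OC(=O)N(CC)CC)Cc1cc(Br)c(OCOC)cc1OCC=C | intermediate
17 | 2-{(2R)-1-[5-bromo-2-hydroxy-4-(methoxymethoxy)phenyl]-3-hydroxypropan-2-yl}-5-(methoxymethoxy)phenyl diethylcarbamate | OC[C@@H](c1ccc(OCOC)cc1OC(=O)N(CC)CC)Cc1cc(Br)c(OCOC)cc1O | intermediate
18 | 2-[(3R)-6-bromo-7-(methoxymethoxy)chroman-3-yl]-5-(methoxymethoxy)phenyl diethylcarbamate | Brc1cc2c(cc1OCOC)OC[C@@H](c1ccc(OCOC)cc1OC(=O)N(CC)CC)C2 | intermediate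
19 | C3'-lithio derivative of 18 (lithium between the carbamate and OMOM groups of ring B) | Brc1cc2c(cc1OCOC)OC[C@@H](c1ccc(OCOC)c([Li])c1OC(=O)N(CC)CC)C2 | intermediate
20 | 6-[(3R)-6-bromo-7-(methoxymethoxy)chroman-3-yl]-3-(methoxymethoxy)-2-(trimethylsilyl)phenyl diethylcarbamate | Brc1cc2c(cc1OCOC)OC[C@@H](c1ccc(OCOC)c([Si](C)(C)C)c1OC(=O)N(CC)CC)C2 | intermediate
21 | C6-lithio derivative of 20 (lithium in place of bromine on ring A) | [Li]c1cc2c(cc1OCOC)OC[C@@H](c1ccc(OCOC)c([Si](C)(C)C)c1OC(=O)N(CC)CC)C2 | intermediate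
22 | C6-arylcopper derived from 21 | [Cu]c1cc2c(cc1OCOC)OC[C@@H](c1ccc(OCOC)c([Si](C)(C)C)c1OC(=O)N(CC)CC)C2 | intermediate
23 | 3-(methoxymethoxy)-6-[(3R)-7-(methoxymethoxy)-6-(3-methylbut-2-en-1-yl)chroman-3-yl]-2-(trimethylsilyl)phenyl diethylcarbamate | CC(C)=CCc1cc2c(cc1OCOC)OC[C@@H](c1ccc(OCOC)c([Si](C)(C)C)c1OC(=O)N(CC)CC)C2 | intermediate
24 | 3-(methoxymethoxy)-6-[(3R)-7-(methoxymethoxy)-6-(3-methylbut-2-en-1-yl)chroman-3-yl]-2-(trimethylsilyl)phenol | CC(C)=CCc1cc2c(cc1OCOC)OC[C@@H](c1ccc(OCOC)c([Si](C)(C)C)c1O)C2 | intermediate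
25 | 3-(methoxymethoxy)-6-[(3R)-7-(methoxymethoxy)-6-(3-methylbut-2-en-1-yl)chroman-3-yl]-2-(trimethylsilyl)phenyl trifluoromethanesulfonate | CC(C)=CCc1cc2c(cc1OCOC)OC[C@@H](c1ccc(OCOC)c([Si](C)(C)C)c1OS(=O)(=O)C(F)(F)F)C2 | intermediate
26 | 3-methylbut-2-enal | CC(C)=CC=O | starting material
27 | ring-B C2'≡C3' aryne: (3R)-7-(methoxymethoxy)-3-[4-(methoxymethoxy)-2,3-didehydrophenyl]-6-(3-methylbut-2-en-1-yl)chromane | CC(C)=CCc1cc2c(cc1OCOC)OC[C@@H](C1=CC=C(OCOC)C#C1)C2 | intermediate
28 | benzoxete: four-membered ring O–CH(CH=CMe2) fused across C2' (O) and C3' (C) of ring B, CH centre unassigned | CC(C)=CCc1cc2c(cc1OCOC)OC[C@@H](c1ccc(OCOC)c3c1OC3C=C(C)C)C2 | intermediate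
29 | (Z)-ortho-quinone methide: ring B as cyclohexadienone with C2'=O and exocyclic C3'=CH–CH=CMe2 | CC(C)=CCc1cc2c(cc1OCOC)OC[C@@H](C1=CC=C(OCOC)/C(=C/C=C(C)C)C1=O)C2 | intermediate
30 | 5-(methoxymethoxy)-8-[(3R)-7-(methoxymethoxy)-6-(3-methylbut-2-en-1-yl)chroman-3-yl]-2,2-dimethyl-2H-chromene | CC(C)=CCc1cc2c(cc1OCOC)OC[C@@H](c1ccc(OCOC)c3c1OC(C)(C)C=C3)C2 | intermediate
31 | 8-[(3R)-7-hydroxy-6-(3-methylbut-2-en-1-yl)chroman-3-yl]-2,2-dimethyl-2H-chromen-5-ol (CNP0332706.1) | CC(C)=CCc1cc2c(cc1O)OC[C@@H](c1ccc(O)c3c1OC(C)(C)C=C3)C2 | target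

**Step count and risks**

Total: 16 steps. Longest linear sequence: 13 steps (steps 1–3, then 7–16; the ring-A arm, steps 4–6 then 7–16, is equally long).

The three steps most likely to fail:

Step 15. The aldehyde oxygen may add at the wrong aryne carbon, because C2' is flanked by the bulky chromanyl group. The aryne may also be lost to an ene reaction at the prenyl double bond, to capture by fluoride or by the ring-C ether oxygen, or the quinone methide may be intercepted by a second aryne. The fallback builds the same pyran ring by the classical route in which the aryl–oxygen bond already exists. It sets out from 18 and comes back at 30. Reductive removal of the carbamate (LiAlH4, THF, 0 °C to rt) should give 2-[(3R)-6-bromo-7-(methoxymethoxy)chroman-3-yl]-5-(methoxymethoxy)phenol F1. O-Alkylation with 3-chloro-3-methylbut-1-yne (DBU, CuCl2 cat., MeCN, 0 °C) should give (3R)-6-bromo-7-(methoxymethoxy)-3-[4-(methoxymethoxy)-2-(2-methylbut-3-yn-2-yloxy)phenyl]chromane F2. Heating (N,N-diethylaniline, 140 °C) should bring about aromatic propargyl Claisen rearrangement to C3', the only free ortho carbon, followed by hydrogen shift and oxa-6π closure to 8-[(3R)-6-bromo-7-(methoxymethoxy)chroman-3-yl]-5-(methoxymethoxy)-2,2-dimethyl-2H-chromene F3. Bromine–lithium exchange, transmetalation to copper and prenyl bromide (n-BuLi; CuBr·SMe2; prenyl bromide, THF, −78 to 0 °C) then give 30.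

Step 11. Deprotonation by the lithium amide may be incomplete or misdirected (metalation next to bromine or at C8 of ring A), or the base may be consumed by the silyl chloride. The fallback changes the order of events and the class of base. It sets out from 18 and comes back at 23. The bromide is exchanged first (n-BuLi; CuBr·SMe2; prenyl bromide, THF, −78 to 0 °C) to give 5-(methoxymethoxy)-2-[(3R)-7-(methoxymethoxy)-6-(3-methylbut-2-en-1-yl)chroman-3-yl]phenyl diethylcarbamate F4. With no aryl bromide left, a conventional alkyllithium ortho-metalation (s-BuLi, TMEDA, THF, −78 °C; then Me3SiCl) should give 23.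

Step 12. The organolithium may attack the carbamate, the aryl anion may be protonated, or allylic transposition (SN2′) may give the 1,1-dimethylallyl isomer. The fallback replaces the organocopper allylation by cross-coupling and olefin metathesis. It sets out from 20 and comes back at 23. Stille coupling with allyltributylstannane (Pd(PPh3)4, toluene, 100 °C) should give 6-[(3R)-6-allyl-7-(methoxymethoxy)chroman-3-yl]-3-(methoxymethoxy)-2-(trimethylsilyl)phenyl diethylcarbamate F5. Cross-metathesis with 2-methylbut-2-ene (second-generation Grubbs catalyst, CH2Cl2, 40 °C) should then give 23.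

Further compounds
F1 | step 15 | 2-[(3R)-6-bromo-7-(methoxymethoxy)chroman-3-yl]-5-(methoxymethoxy)phenol | Brc1cc2c(cc1OCOC)OC[C@@H](c1ccc(OCOC)cc1O)C2
F2 | step 15 | (3R)-6-bromo-7-(methoxymethoxy)-3-[4-(methoxymethoxy)-2-(2-methylbut-3-yn-2-yloxy)phenyl]chromane | Brc1cc2c(cc1OCOC)OC[C@@H](c1ccc(OCOC)cc1OC(C)(C)C#C)C2
F3 | step 15 | 8-[(3R)-6-bromo-7-(methoxymethoxy)chroman-3-yl]-5-(methoxymethoxy)-2,2-dimethyl-2H-chromene | Brc1cc2c(cc1OCOC)OC[C@@H](c1ccc(OCOC)c3c1OC(C)(C)C=C3)C2
F4 | step 11 | 5-(methoxymethoxy)-2-[(3R)-7-(methoxymethoxy)-6-(3-methylbut-2-en-1-yl)chroman-3-yl]phenyl diethylcarbamate | CC(C)=CCc1cc2c(cc1OCOC)OC[C@@H](c1ccc(OCOC)cc1OC(=O)N(CC)CC)C2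
F5 | step 12 | 6-[(3R)-6-allyl-7-(methoxymethoxy)chroman-3-yl]-3-(methoxymethoxy)-2-(trimethylsilyl)phenyl diethylcarbamate | C=CCc1cc2c(cc1OCOC)OC[C@@H](c1ccc(OCOC)c([Si](C)(C)C)c1OC(=O)N(CC)CC)C2
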